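## The problem

The target is an elemanolide. Its cyclohexane carries, in ring order: the quaternary C10 (methyl C14, vinyl C1=C2), C9H2, C8 (acyloxy), C7 and C6 (trans-fused α-methylene-γ-butyrolactone with C11=C13, C12=O and the ring oxygen on C6), and C5 (3-hydroxyprop-1-en-2-yl, C4=C3, C15–OH). All five stereocentres (5R,6R,7R,8S,10S) sit on this ring. In the chair the substituents at C5, C6, C7 and C8 are equatorial and mutually trans, and C10 has an axial methyl and an equatorial vinyl group. C5 to C8 can therefore be relayed from one another by chair-controlled reactions. C10 is quaternary, bears two groups of similar size and cannot be equilibrated, so it must be set kinetically against a neighbour, and the absolute configuration must come from one early centre. The fragile groups are the methylene lactone (a Michael acceptor), the (Z)-2-(hydroxymethyl)but-2-enoate (the less stable geometry), three terminal alkenes that forbid hydrogenation or ozonolysis, and C5, which is allylic and α to C6 whenever C6 is a carbonyl. The feature that opens the problem is that the C8 oxygen and an oxidised C6 can be joined as a six-membered lactone O–C8–C9–C10–C5–C6(=O). In that ring C10 is the β-carbon and C5 the α-carbon of an unsaturated ester whose only stereocentre is C8, so a conjugate addition with enolate trapping can set both from C8.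

## Retrosynthesis

**Ester and protecting groups.** The two primary silyl ethers of 27 are removed last to give target 28. The C8–O acyl bond of 27 is cut to alcohol 18 and acid 25. This cut comes last because the (Z)-acyl group is the most easily isomerised part of the molecule and should meet as few reagents as possible. Acid 25 is cut at its C–CO2H bond to bromoalkene 23, which comes from crotonaldehyde 19 through 21 and 22. The forward reactions must keep the alkene geometry, which bromine–lithium exchange and carboxylation do.

**Lactone.** The O–C12 bond of 17 (the silyl-protected form of 18) is cut and C12 is lowered to an allylic alcohol (15) and then to a methyl group (14). This leaves an isopropenyl carbinol and avoids bringing C12 in as a separate carbon; the alternative, α-methylenation of a saturated lactone, would need C11 and C12 to be built first. The forward steps must oxidise one allylic methyl in the presence of the C4=C3 alkene, which its allylic silyloxy group deactivates.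

**Carbocycle.** In 14 the C6–C7 bond is cut (carbonyl-ene retron) to aldehyde 13. Against C5–C6 or C9–C10, this bond lies between two oxygen-bearing carbons and away from the quaternary centre. The precursor is an open chain with only three stereocentres (C5, C8, C10), and the forward closure has an all-equatorial chair available.

**Chain to lactone.** Aldehyde 13 is traced through bis-silyl ether 12 and diol 11 to δ-lactone 10, in which C6 and the C8 oxygen are tied. The acyclic 1,3-relationship C8/C10 and the 1,2-relationship C10/C5 become ring problems.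

**Key disconnection.** In 10 the bonds C10–C1 and C5–C4 are cut. This gives dihydropyranone 5, vinylmagnesium bromide 8 and bromoallyl ether 7. Two skeletal bonds and two stereocentres are removed at once, and C15 arrives already oxidised. The forward reaction must add vinyl trans to the C8 substituent and place C4 trans to vinyl without later epimerisation at C5.

**Dihydropyranone.** 5 is cut at C8–C9 and at the lactone C–O bond to silyl dienolate 3 (from ester 1) and enal 4, a catalytic asymmetric vinylogous aldol. Ether 7 comes from alcohol 6.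

## Roads not taken

**Alternative 1:** The cut is C10–C1 together with a temporary C9–C2 bond. Enone A1 (C8=O, C9=C10) is irradiated with vinyl acetate to give the cis-fused cyclobutane A2. A later ketyl-type cleavage of C9–C2 with loss of acetate would release the vinyl group on C10.
- Merits: the quaternary centre is made on a ring that already holds C5, C6 and C7, and the adjacent C5 substituent shields one face. This facial control is arguably more secure than the 1,3-relay from C8 used here, which is conceded.
- Weak points: A1 must be prepared with three contiguous stereocentres and a masked C4 ketone. Only the head-to-tail adduct can release a vinyl group, and vinyl acetate gives regioisomer mixtures. After fragmentation the C8 ketone must be reduced, C4 methylenated and the lactone α-methylenated.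
- Comparison: the chosen plan sets C10 and C5 in one operation on a lactone made in two steps and carries C15–O and the C4 methylene from the start.

**Alternative 2:** The cut is C6–C7 plus O–C12. CrCl2 converts the allylic bromide of A3 into an allylchromium species that adds through C7 to the C6 aldehyde, and the alkoxide closes onto the ester to give A4.
- Merits: carbocycle, two stereocentres and the complete methylene lactone form in one mild step. This endgame is about two steps shorter than the one chosen here, with no oxidation at C12.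
- Weak points: A3 is acyclic and must already contain C5, C8 and the quaternary C10 in the right relative configuration, with no ring to relay them. It also combines an epimerisable α-alkenyl aldehyde with a bromomethyl acrylate. Such closures often favour the cis-lactone, so the trans fusion is not assured.
- Comparison: the chosen plan uses the same C6–C7 cut with a simpler ene partner. It pays with an allylic oxidation and an oxidative lactonisation, and gains the lactone template for C5 and C10.

**Alternative 3:** The cut is C5–C6. Under Me2AlCl the C6 aldehyde of A5 combines with the C5=C4 alkene to give cyclohexanol A6 with a C5 isopropenyl group.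
- Merits: the closure is of the same reliable isopulegol type. The C7 acetate arm already holds C11 and C12, so no C–H oxidation at C12 is needed; in this respect it is better prepared than the chosen route.
- Weak points: the new bond forms directly beside the quaternary C10. C10 must be created stereoselectively in an open chain relative to C8. C15 is still a methyl, so a late allylic oxidation and an α-methylenation remain.
- Comparison: the chosen plan closes the ring away from C10, sets C10 on a ring from C8, and brings the C15 oxygen in with the bromoallyl ether.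

Key step: step 4

Assumption: (S)-Tol-BINAP is taken to give the (S)-lactone 5 in step 2; if the sense of induction is the opposite, the (R)-ligand is used and nothing else changes.

## Route

Step 1
Reactants: 1 ethyl 3-methylbut-2-enoate
Product: 3 1-ethoxy-3-methyl-1-(trimethylsilyloxy)buta-1,3-diene, via lithium dienolate 2 (not isolated)
Conditions: LiN(iPr)2, THF, −78 °C; then Me3SiCl, −78 °C → rt
Reagents that add atoms: chlorotrimethylsilane, C[Si](C)(C)Cl
Why: γ-Deprotonation of the ester gives the extended lithium dienolate 2, which is silylated on oxygen; this is the standard preparation of a silyl dienolate for vinylogous Mukaiyama aldol reactions.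

Step 2
Reactants: 3 silyl dienolate; 4 3-methylbut-2-enal
Product: 5 (6S)-4-methyl-6-(2-methylprop-1-en-1-yl)-5,6-dihydro-2H-pyran-2-one
Conditions: Cu(OTf)2 (10 mol %), (S)-Tol-BINAP (11 mol %), Bu4N[Ph3SiF2] (20 mol %), THF, −78 °C → rt
Reagents that add atoms: none
Why: Catalytic asymmetric vinylogous Mukaiyama aldol addition; the copper fluoride–bisphosphine complex (monovalent copper) formed in the flask turns 3 into a copper dienolate that adds through its γ-carbon to the enal, a substrate class this catalyst handles well, and the β-methyl dienolate gives a (Z)-aldolate that lactonises directly. C8, the only centre set by a reagent in the route, comes from face selection by the chiral ligand.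

Step 3
Reactants: 6 2-bromoprop-2-en-1-ol
Product: 7 tert-butyl[(2-bromoprop-2-en-1-yl)oxy]diphenylsilane
Conditions: t-BuPh2SiCl, imidazole, CH2Cl2, rt
Reagents that add atoms: tert-butyl(chloro)diphenylsilane, CC(C)(C)[Si](Cl)(c1ccccc1)c1ccccc1
Why: Routine silylation of a primary allylic alcohol; the acid-stable tert-butyldiphenylsilyl group is chosen to outlast the triethylsilyl ether used later at C8.

Step 4
Reactants: 5 (6S)-dihydropyranone; 8 vinylmagnesium bromide; 7 bromoallyl silyl ether
Product: 10 (3R,4S,6S)-3-[3-(tert-butyldiphenylsilyloxy)prop-1-en-2-yl]-4-ethenyl-4-methyl-6-(2-methylprop-1-en-1-yl)oxan-2-one, via silyl ketene acetal 9 (not isolated)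
Conditions: 8, CuBr·SMe2 (10 mol %), Me3SiCl, THF, −78 → −40 °C; volatiles removed; then 7, ZnF2, Pd2(dba)3 (2.5 mol %), P(tBu)3 (10 mol %), DMF, 60 °C
Reagents that add atoms: none
Why: Proposed new method: copper catalysis (CuBr·SMe2, monovalent copper) transfers vinyl from 8 to C10 of 5 while Me3SiCl traps the enolate as silyl ketene acetal 9, and 9 is then alkenylated at C5 by 7 in a zerovalent palladium cycle (oxidative addition into C–Br, ZnF2-assisted transfer of the enolate to palladium, reductive elimination forming C5–C4). The closest known reactions are chlorosilane-accelerated cuprate additions to 6-substituted 5,6-dihydropyran-2-ones, the ZnF2-promoted palladium-catalysed α-arylation of trimethylsilyl ketene acetals, and the α-alkenylation of zinc ester enolates with bromoalkenes; combining them in one flask on a β,β-disubstituted lactone is new. No ring closes. C10 is set by C8: the half-chair of 5 holds the 2-methylpropenyl group pseudo-equatorial and vinyl enters axially on the opposite face, so vinyl ends trans to the C8 substituent. C5 is set by C10: in 9 the new vinyl group is pseudo-axial and the palladium-bound alkenyl group is delivered to the face away from it, giving C4 trans to vinyl. Both selectivities are kinetic, and the nearly neutral fluoride and zinc activation is chosen so that the α-alkenyl lactone is neither epimerised nor isomerised into conjugation. The step needs 1,4- over 1,2-addition of the Grignard reagent, which copper and the chlorosilane secure, and coupling at a neopentyl-type enolate carbon, for which the small planar alkenyl partner and the bulky electron-rich phosphine are chosen.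

Step 5
Reactants: 10 lactone
Product: 11 (2R,3S,5S)-2-[3-(tert-butyldiphenylsilyloxy)prop-1-en-2-yl]-3-ethenyl-3,7-dimethyloct-6-ene-1,5-diol
Conditions: LiAlH4, Et2O, −20 → 0 °C
Reagents that add atoms: none
Why: Hydride reduction of a δ-lactone to the 1,5-diol exposes the C6 and C8 oxygens; the silyl ether and isolated alkenes are inert, and low temperature keeps C5 intact until the carbonyl is gone.

Step 6
Reactants: 11 diol
Product: 12 bis(triethylsilyl) ether of 11
Conditions: Et3SiOTf, 2,6-lutidine, CH2Cl2, −78 → 0 °C
Reagents that add atoms: triethylsilyl trifluoromethanesulfonate, CC[Si](CC)(CC)OS(=O)(=O)C(F)(F)F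
Why: Exhaustive silylation of a primary and a secondary allylic alcohol with a silyl triflate and a hindered base; no selectivity is needed here.

Step 7
Reactants: 12 bis(triethylsilyl) ether
Product: 13 (2R,3S,5S)-2-[3-(tert-butyldiphenylsilyloxy)prop-1-en-2-yl]-3-ethenyl-3,7-dimethyl-5-(triethylsilyloxy)oct-6-enal
Conditions: (COCl)2, DMSO, CH2Cl2, −78 → −40 °C; then iPr2NEt, −78 → 0 °C
Reagents that add atoms: none
Why: Swern conditions cleave and oxidise a primary triethylsilyl ether directly to the aldehyde while secondary triethylsilyl and tert-butyldiphenylsilyl ethers survive, a known chemoselective variant of the Swern oxidation; the hindered amine and low temperature limit epimerisation at C5.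

Step 8
Reactants: 13 aldehyde
Product: 14 (1R,2R,3S,5S,6S)-2-[3-(tert-butyldiphenylsilyloxy)prop-1-en-2-yl]-3-ethenyl-3-methyl-6-(prop-1-en-2-yl)-5-(triethylsilyloxy)cyclohexan-1-ol
Conditions: Me2AlCl, CH2Cl2, −78 °C
Reagents that add atoms: none
Why: Intramolecular carbonyl-ene reaction of the isopulegol type promoted by Me2AlCl, which also scavenges protons: C6 bonds to C7 and a hydrogen of a C11 methyl passes to oxygen through a chair transition state. With the C5 and C8 substituents and the C10 vinyl group equatorial (C10 methyl axial), the forming C6–O and C7–isopropenyl bonds are also equatorial, which gives the trans,trans arrangement of the target at C6 and C7.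

Step 9
Reactants: 14 cyclohexanol
Product: 15 (1R,2R,3S,5S,6S)-2-[3-(tert-butyldiphenylsilyloxy)prop-1-en-2-yl]-3-ethenyl-6-(3-hydroxyprop-1-en-2-yl)-3-methyl-5-(triethylsilyloxy)cyclohexan-1-ol
Conditions: SeO2 (cat.), t-BuOOH, CH2Cl2, 0 °C → rt
Reagents that add atoms: tert-butyl hydroperoxide, CC(C)(C)OO
Why: Allylic oxidation (ene reaction, then 2,3-sigmatropic shift) hydroxylates the methyl of the isopropenyl group; the C4=C3 alkene is deactivated by its allylic silyloxy group and shielded by the silyl group, and the vinyl group has no allylic hydrogen. Any further oxidation at C12 gives the open form of lactol 16 and converges in step 10.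

Step 10
Reactants: 15 diol
Product: 17 (3aS,4S,6S,7R,7aR)-7-[3-(tert-butyldiphenylsilyloxy)prop-1-en-2-yl]-6-ethenyl-6-methyl-3-methylidene-4-(triethylsilyloxy)hexahydro-1-benzofuran-2(3H)-one, via lactol 16 (not isolated)
Conditions: TEMPO (cat.), PhI(OAc)2, CH2Cl2, rt
Reagents that add atoms: none
Why: Oxidative lactonisation of a 1,4-diol: the primary allylic alcohol is oxidised first, the aldehyde is captured by the C6 hydroxyl as lactol 16, and this is oxidised to the trans-fused α-methylene lactone; silyl ethers, alkenes and C6 are untouched.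

Step 11
Reactants: 17 silyl-protected lactone
Product: 18 (3aR,4S,6S,7R,7aR)-7-[3-(tert-butyldiphenylsilyloxy)prop-1-en-2-yl]-6-ethenyl-4-hydroxy-6-methyl-3-methylidenehexahydro-1-benzofuran-2(3H)-one
Conditions: PPTS, MeOH–CH2Cl2, 0 °C
Reagents that add atoms: none
Why: Mild acid methanolysis removes a secondary triethylsilyl ether much faster than a primary tert-butyldiphenylsilyl ether, a standard selective desilylation; the methylene lactone is stable to these non-nucleophilic acidic conditions.

Step 12
Reactants: 19 (E)-but-2-enal
Product: 21 (2Z)-2-bromobut-2-enal, via 2,3-dibromobutanal 20 (not isolated)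
Conditions: Br2, CH2Cl2, 0 °C; then Et3N, 0 °C → rt
Reagents that add atoms: bromine, BrBr
Why: Bromine addition followed by amine-induced loss of HBr from dibromide 20 is the standard route to α-bromo enals; the product is the more stable (Z)-isomer with methyl trans to the formyl group.

Step 13
Reactants: 21 (2Z)-2-bromobut-2-enal
Product: 22 (2Z)-2-bromobut-2-en-1-ol
Conditions: NaBH4, CeCl3·7H2O, MeOH, 0 °C
Reagents that add atoms: none
Why: Luche reduction gives clean 1,2-reduction of the α-bromo enal without touching the C–Br bond or the alkene geometry.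

Step 14
Reactants: 22 (2Z)-2-bromobut-2-en-1-ol
Product: 23 {[(2Z)-2-bromobut-2-en-1-yl]oxy}(tert-butyl)dimethylsilane
Conditions: t-BuMe2SiCl, imidazole, CH2Cl2, rt
Reagents that add atoms: tert-butyl(chloro)dimethylsilane, CC(C)(C)[Si](C)(C)Cl
Why: Routine silylation of a primary allylic alcohol.

Step 15
Reactants: 23 bromoalkene
Product: 25 (2Z)-2-{[(tert-butyldimethylsilyl)oxy]methyl}but-2-enoic acid, via alkenyllithium 24 (not isolated)
Conditions: t-BuLi (2 equiv), Et2O, −78 °C; CO2; aq. citric acid work-up
Reagents that add atoms: carbon dioxide, O=C=O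
Why: Bromine–lithium exchange of an alkenyl bromide and carboxylation both proceed with retention of geometry, the classical route to angelic-type (Z)-acids; at −78 °C the 2-lithioallyl silyl ether neither eliminates nor undergoes silyl migration.

Step 16
Reactants: 25 acid; 18 alcohol
Product: 27 (3aR,4S,6S,7R,7aR)-7-[3-(tert-butyldiphenylsilyloxy)prop-1-en-2-yl]-6-ethenyl-6-methyl-3-methylidene-2-oxooctahydro-1-benzofuran-4-yl (2Z)-2-{[(tert-butyldimethylsilyl)oxy]methyl}but-2-enoate, via mixed anhydride 26 (not isolated)
Conditions: 2,4,6-Cl3C6H2COCl, Et3N, toluene, rt; then 18, toluene, 75 °C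
Reagents that add atoms: none
Why: Yamaguchi esterification through mixed anhydride 26; run without a nucleophilic pyridine catalyst, this is the established way to acylate hindered secondary alcohols with angelic-type acids without isomerisation to the (E)-ester. The alcohol attacks the less hindered alkenoyl carbonyl of 26.

Step 17
Reactants: 27 bis-silyl ether
Product: 28 (3aR,4S,6S,7R,7aR)-6-ethenyl-7-(3-hydroxyprop-1-en-2-yl)-6-methyl-3-methylidene-2-oxooctahydro-1-benzofuran-4-yl (2Z)-2-(hydroxymethyl)but-2-enoate
Conditions: HF·pyridine, pyridine, THF, 0 °C → rt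
Reagents that add atoms: none
Why: Buffered HF·pyridine cleaves both primary allylic silyl ethers under non-basic conditions, so the methylene lactone, the (Z)-enoate and the ester linkage are preserved.

## Compound list

1 | ethyl 3-methylbut-2-enoate | CCOC(=O)C=C(C)C | starting material
2 | lithium 1-ethoxy-3-methylbuta-1,3-dien-1-olate | [Li]OC(OCC)=CC(C)=C | intermediate (not isolated)
3 | 1-ethoxy-3-methyl-1-(trimethylsilyloxy)buta-1,3-diene (ketene acetal geometry not defined) | C=C(C)C=C(OCC)O[Si](C)(C)C | intermediate
4 | 3-methylbut-2-enal | CC(C)=CC=O | starting material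
5 | (6S)-4-methyl-6-(2-methylprop-1-en-1-yl)-5,6-dihydro-2H-pyran-2-one | CC(C)=C[C@@H]1CC(C)=CC(=O)O1 | intermediate
6 | 2-bromoprop-2-en-1-ol | C=C(Br)CO | starting material
7 | tert-butyl[(2-bromoprop-2-en-1-yl)oxy]diphenylsilane | C=C(Br)CO[Si](c1ccccc1)(c1ccccc1)C(C)(C)C | intermediate
8 | vinylmagnesium bromide | C=C[Mg]Br | starting material
9 | trimethyl{[(4S,6S)-4-ethenyl-4-methyl-6-(2-methylprop-1-en-1-yl)-5,6-dihydro-4H-pyran-2-yl]oxy}silane | C=C[C@]1(C)C[C@@H](C=C(C)C)OC(O[Si](C)(C)C)=C1 | intermediate (not isolated)
10 | (3R,4S,6S)-3-[3-(tert-butyldiphenylsilyloxy)prop-1-en-2-yl]-4-ethenyl-4-methyl-6-(2-methylprop-1-en-1-yl)oxan-2-one | C=C[C@]1(C)C[C@@H](C=C(C)C)OC(=O)[C@H]1C(=C)CO[Si](c2ccccc2)(c2ccccc2)C(C)(C)C | intermediate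
11 | (2R,3S,5S)-2-[3-(tert-butyldiphenylsilyloxy)prop-1-en-2-yl]-3-ethenyl-3,7-dimethyloct-6-ene-1,5-diol | C=C[C@](C)(C[C@@H](C=C(C)C)O)[C@@H](CO)C(=C)CO[Si](c1ccccc1)(c1ccccc1)C(C)(C)C | intermediate
12 | (2R,3S,5S)-2-[3-(tert-butyldiphenylsilyloxy)prop-1-en-2-yl]-3-ethenyl-3,7-dimethyl-1,5-bis(triethylsilyloxy)oct-6-ene | C=C[C@](C)(C[C@@H](C=C(C)C)O[Si](CC)(CC)CC)[C@@H](CO[Si](CC)(CC)CC)C(=C)CO[Si](c1ccccc1)(c1ccccc1)C(C)(C)C | intermediate
13 | (2R,3S,5S)-2-[3-(tert-butyldiphenylsilyloxy)prop-1-en-2-yl]-3-ethenyl-3,7-dimethyl-5-(triethylsilyloxy)oct-6-enal | C=C[C@](C)(C[C@@H](C=C(C)C)O[Si](CC)(CC)CC)[C@@H](C=O)C(=C)CO[Si](c1ccccc1)(c1ccccc1)C(C)(C)C | intermediate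
14 | (1R,2R,3S,5S,6S)-2-[3-(tert-butyldiphenylsilyloxy)prop-1-en-2-yl]-3-ethenyl-3-methyl-6-(prop-1-en-2-yl)-5-(triethylsilyloxy)cyclohexan-1-ol | C=C[C@]1(C)C[C@H](O[Si](CC)(CC)CC)[C@@H](C(C)=C)[C@H](O)[C@H]1C(=C)CO[Si](c2ccccc2)(c2ccccc2)C(C)(C)C | intermediate
15 | (1R,2R,3S,5S,6S)-2-[3-(tert-butyldiphenylsilyloxy)prop-1-en-2-yl]-3-ethenyl-6-(3-hydroxyprop-1-en-2-yl)-3-methyl-5-(triethylsilyloxy)cyclohexan-1-ol | C=C[C@]1(C)C[C@H](O[Si](CC)(CC)CC)[C@@H](C(=C)CO)[C@H](O)[C@H]1C(=C)CO[Si](c2ccccc2)(c2ccccc2)C(C)(C)C | intermediate
16 | (3aS,4S,6S,7R,7aR)-7-[3-(tert-butyldiphenylsilyloxy)prop-1-en-2-yl]-6-ethenyl-6-methyl-3-methylidene-4-(triethylsilyloxy)octahydro-1-benzofuran-2-ol (mixture at C2) | C=C[C@]1(C)C[C@H](O[Si](CC)(CC)CC)[C@H]2C(=C)C(O)O[C@@H]2[C@H]1C(=C)CO[Si](c3ccccc3)(c3ccccc3)C(C)(C)C | intermediate (not isolated)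
17 | (3aS,4S,6S,7R,7aR)-7-[3-(tert-butyldiphenylsilyloxy)prop-1-en-2-yl]-6-ethenyl-6-methyl-3-methylidene-4-(triethylsilyloxy)hexahydro-1-benzofuran-2(3H)-one | C=C[C@]1(C)C[C@H](O[Si](CC)(CC)CC)[C@H]2C(=C)C(=O)O[C@@H]2[C@H]1C(=C)CO[Si](c3ccccc3)(c3ccccc3)C(C)(C)C | intermediate
18 | (3aR,4S,6S,7R,7aR)-7-[3-(tert-butyldiphenylsilyloxy)prop-1-en-2-yl]-6-ethenyl-4-hydroxy-6-methyl-3-methylidenehexahydro-1-benzofuran-2(3H)-one | C=C[C@]1(C)C[C@H](O)[C@H]2C(=C)C(=O)O[C@@H]2[C@H]1C(=C)CO[Si](c3ccccc3)(c3ccccc3)C(C)(C)C | intermediate
19 | (E)-but-2-enal | C/C=C/C=O | starting material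
20 | 2,3-dibromobutanal (diastereomer mixture) | CC(Br)C(Br)C=O | intermediate (not isolated)
21 | (2Z)-2-bromobut-2-enal | C/C=C(\Br)C=O | intermediate
22 | (2Z)-2-bromobut-2-en-1-ol | C/C=C(\Br)CO | intermediate
23 | {[(2Z)-2-bromobut-2-en-1-yl]oxy}(tert-butyl)dimethylsilane | C/C=C(\Br)CO[Si](C)(C)C(C)(C)C | intermediate
24 | alkenyllithium from 23 (lithium in place of bromine, geometry retained) | C/C=C(\[Li])CO[Si](C)(C)C(C)(C)C | intermediate (not isolated)
25 | (2Z)-2-{[(tert-butyldimethylsilyl)oxy]methyl}but-2-enoic acid | C/C=C(\C(=O)O)CO[Si](C)(C)C(C)(C)C | intermediate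
26 | (2Z)-2-{[(tert-butyldimethylsilyl)oxy]methyl}but-2-enoic 2,4,6-trichlorobenzoic anhydride | C/C=C(\C(=O)OC(=O)c1c(Cl)cc(Cl)cc1Cl)CO[Si](C)(C)C(C)(C)C | intermediate (not isolated)
27 | (3aR,4S,6S,7R,7aR)-7-[3-(tert-butyldiphenylsilyloxy)prop-1-en-2-yl]-6-ethenyl-6-methyl-3-methylidene-2-oxooctahydro-1-benzofuran-4-yl (2Z)-2-{[(tert-butyldimethylsilyl)oxy]methyl}but-2-enoate | C=C[C@]1(C)C[C@H](OC(=O)/C(=C\C)CO[Si](C)(C)C(C)(C)C)[C@H]2C(=C)C(=O)O[C@@H]2[C@H]1C(=C)CO[Si](c3ccccc3)(c3ccccc3)C(C)(C)C | intermediate
28 | (3aR,4S,6S,7R,7aR)-6-ethenyl-7-(3-hydroxyprop-1-en-2-yl)-6-methyl-3-methylidene-2-oxooctahydro-1-benzofuran-4-yl (2Z)-2-(hydroxymethyl)but-2-enoate | C=C[C@]1(C)C[C@H](OC(=O)/C(=C\C)CO)[C@H]2C(=C)C(=O)O[C@@H]2[C@H]1C(=C)CO | target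

## Step count and risks

Total step count: 17. Longest linear sequence: 12 steps (1, 2, 4 to 11, 16, 17); steps 3 and 12 to 15 are side branches.

**Step 4 (key step, proposed new method).** The most likely failure is slow transfer of the hindered enolate to palladium, so that protodesilylation outruns coupling. Prolonged heating could also erode facial selectivity or epimerise C5. The fallback uses known reactions and sets out from 5. The copper-catalysed, chlorosilane-assisted vinyl addition is run alone and worked up with aqueous acid to give the conjugate adduct (4R,6S)-4-ethenyl-4-methyl-6-(2-methylprop-1-en-1-yl)oxan-2-one F1. Its lithium enolate (LiN(iPr)2, THF, −78 °C) is added to the tert-butyldiphenylsilyl ether of hydroxyacetone, anti to the axial vinyl group, to give the β-hydroxy lactone F2. Dehydration toward the methyl group (Burgess reagent, benzene, 50 °C) returns to the route at 10.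

**Step 2.** Enantioselectivity may be insufficient, or lactonisation may stop at the open hydroxy ester where the (E)-enoate forms. The fallback sets out from 4. Asymmetric methallylboration (B-methallyldiisopinocampheylborane, antipode chosen for the S carbinol; Et2O, −78 °C; NaOH, H2O2) should give (4S)-2,6-dimethylhepta-1,5-dien-4-ol F3. Acryloyl chloride and Et3N give the acrylate F4. Ring-closing metathesis with second-generation Grubbs catalyst (CH2Cl2, reflux) closes the trisubstituted enoate and comes back at 5.

**Step 7.** The amine base may epimerise C5 or move the C4=C3 double bond into conjugation, and the hindered primary silyl ether may cleave incompletely. The fallback sets out from 10 and keeps C6 at the acid oxidation level. Me(MeO)NH·HCl and Me3Al (CH2Cl2, 0 °C → rt) open the lactone to the hydroxy Weinreb amide F5. Et3SiOTf and 2,6-lutidine give its triethylsilyl ether F6. iBu2AlH (THF, −78 °C) releases the aldehyde under base-free conditions and rejoins the route at 13.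

**Step 8.** The Lewis acid may ionise the allylic C8 silyl ether, chloride may capture the developing C11 cation, or C5 may epimerise through the aluminium enolate, giving poor facial selectivity. The fallback sets out from 13 and replaces the cationic ene closure by an organochromium allylation. SeO2 (cat.) and t-BuOOH oxidise the (E)-methyl of the trisubstituted alkene to the (E)-allylic alcohol F7. N-bromosuccinimide and Me2S give the allylic bromide F8. CrCl2 (divalent chromium, THF, rt) forms an allylchromium species that adds through C7 to the C6 aldehyde and returns to 14; the trans outcome at C6/C7 would have to be confirmed.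

**Step 9.** Site selectivity may be poor (oxidation at C15 or at C5–H of the other alkene), or the allylic alcohol may be overoxidised. The fallback sets out from 14. m-Chloroperbenzoic acid with NaHCO3 (CH2Cl2, 0 °C) should epoxidise the more electron-rich isopropenyl group to give the epoxide F9. Et2Al(TMP) (diethylaluminium 2,2,6,6-tetramethylpiperidide, toluene, 0 °C) isomerises it by abstraction of a methyl hydrogen and comes back at 15.

**Step 16.** The activated acid may isomerise from Z to E through reversible conjugate addition of the amine, or the hindered C8 hydroxyl may acylate slowly. The fallback sets out from 18 and 23 and forms the acyl carbon on the alcohol. Palladium-catalysed alkoxycarbonylation of 23 with 18 as the nucleophile (Pd(OAc)2, Xantphos, CO, Et3N, toluene, 80 °C) keeps the alkene geometry and returns directly to 27; no new compound is made.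

## Further compounds

F1 | step 4 | (4R,6S)-4-ethenyl-4-methyl-6-(2-methylprop-1-en-1-yl)oxan-2-one | C=C[C@]1(C)C[C@@H](C=C(C)C)OC(=O)C1
F2 | step 4 | β-hydroxy lactone: 10 with the C4=C3 double bond replaced by C4(OH)(CH3), carbinol centre unassigned | C=C[C@]1(C)C[C@@H](C=C(C)C)OC(=O)[C@H]1C(C)(O)CO[Si](c2ccccc2)(c2ccccc2)C(C)(C)C
F3 | step 2 | (4S)-2,6-dimethylhepta-1,5-dien-4-ol | CC(C)=C[C@@H](O)CC(C)=C
F4 | step 2 | (4S)-2,6-dimethylhepta-1,5-dien-4-yl prop-2-enoate | CC(C)=C[C@@H](OC(=O)C=C)CC(C)=C
F5 | step 7 | (2R,3S,5S)-2-[3-(tert-butyldiphenylsilyloxy)prop-1-en-2-yl]-3-ethenyl-5-hydroxy-N-methoxy-N,3,7-trimethyloct-6-enamide | C=C[C@](C)(C[C@@H](C=C(C)C)O)[C@@H](C(=O)N(C)OC)C(=C)CO[Si](c1ccccc1)(c1ccccc1)C(C)(C)C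
F6 | step 7 | triethylsilyl ether of F5 at the C5 hydroxyl | C=C[C@](C)(C[C@@H](C=C(C)C)O[Si](CC)(CC)CC)[C@@H](C(=O)N(C)OC)C(=C)CO[Si](c1ccccc1)(c1ccccc1)C(C)(C)C
F7 | step 8 | (2R,3S,5S,6E)-2-[3-(tert-butyldiphenylsilyloxy)prop-1-en-2-yl]-3-ethenyl-8-hydroxy-3,7-dimethyl-5-(triethylsilyloxy)oct-6-enal | C=C[C@](C)(C[C@@H](/C=C(\C)CO)O[Si](CC)(CC)CC)[C@@H](C=O)C(=C)CO[Si](c1ccccc1)(c1ccccc1)C(C)(C)C
F8 | step 8 | (2R,3S,5S,6E)-8-bromo-2-[3-(tert-butyldiphenylsilyloxy)prop-1-en-2-yl]-3-ethenyl-3,7-dimethyl-5-(triethylsilyloxy)oct-6-enal | C=C[C@](C)(C[C@@H](/C=C(\C)CBr)O[Si](CC)(CC)CC)[C@@H](C=O)C(=C)CO[Si](c1ccccc1)(c1ccccc1)C(C)(C)C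
F9 | step 9 | epoxide of 14 at the isopropenyl double bond (2-methyloxiran-2-yl group on C7, oxirane centre unassigned) | C=C[C@]1(C)C[C@H](O[Si](CC)(CC)CC)[C@@H](C2(C)CO2)[C@H](O)[C@H]1C(=C)CO[Si](c3ccccc3)(c3ccccc3)C(C)(C)C
F0 | step 16 | none | none
A1 | alternative 1 | cyclohexenone for the photocycloaddition (C8 ketone, C9=C10 with the C10 methyl, C5 with the dioxolane-masked C4 ketone and CH2OSi(t-Bu)Ph2, C6 tert-butyldimethylsilyl ether, C7 tert-butyl acetate arm) | O=C1C=C(C)[C@H](C2(CO[Si](c3ccccc3)(c3ccccc3)C(C)(C)C)OCCO2)[C@@H](O[Si](C)(C)C(C)(C)C)[C@@H]1CC(=O)OC(C)(C)C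
A2 | alternative 1 | cis-fused cyclobutane photoadduct with the acetoxy group on C1 | O=C1[C@H]2C[C@H](OC(C)=O)[C@@]2(C)[C@H](C3(CO[Si](c4ccccc4)(c4ccccc4)C(C)(C)C)OCCO3)[C@@H](O[Si](C)(C)C(C)(C)C)[C@@H]1CC(=O)OC(C)(C)C
A3 | alternative 2 | acyclic C6 aldehyde with a methyl (Z)-2-(bromomethyl)alk-2-enoate terminus, C8 p-methoxybenzyl ether, C15 tert-butyldiphenylsilyl ether | C=C[C@](C)(C[C@H](OCc1ccc(OC)cc1)/C=C(\CBr)C(=O)OC)[C@@H](C=O)C(=C)CO[Si](c1ccccc1)(c1ccccc1)C(C)(C)C
A4 | alternative 2 | trans-fused α-methylene lactone with C8 p-methoxybenzyl ether and C15 tert-butyldiphenylsilyl ether | C=C[C@]1(C)C[C@H](OCc3ccc(OC)cc3)[C@H]2C(=C)C(=O)O[C@@H]2[C@H]1C(=C)CO[Si](c3ccccc3)(c3ccccc3)C(C)(C)C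
A5 | alternative 3 | acyclic C6 aldehyde with the C5=C4 2-methylpropenyl group on the quaternary C10, C8 tert-butyldiphenylsilyl ether, C7 tert-butyl acetate arm | C=C[C@@](C)(C=C(C)C)C[C@H](O[Si](c1ccccc1)(c1ccccc1)C(C)(C)C)[C@@H](CC(=O)OC(C)(C)C)C=O
A6 | alternative 3 | cyclohexanol with C6–OH and C5 isopropenyl (C15 still a methyl) | C=C[C@]1(C)C[C@H](O[Si](c2ccccc2)(c2ccccc2)C(C)(C)C)[C@@H](CC(=O)OC(C)(C)C)[C@H](O)[C@H]1C(C)=C
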